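## Retrosynthetic overview

1. The C7'–C8' bond is cut last: a CuI-catalysed Grignard opening of a cis-epoxide made from D-threonine sets C8' by inversion; oxidation of the freed C9'–OH and desilylation then give the target.
2. C10' is relayed from threonine: the epoxide carbon C9' directs an anti-selective ketone reduction and is itself erased in the final oxidation.
3. Key bond C5'–C6', together with the (E)-C3'=C4' olefin: Johnson–Claisen [3,3]-sigmatropic rearrangement of an isopropenyl carbinol made from the prenyl end of the linalool chain.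
4. C2 comes from (R)-linalool with its C–O bond never broken: hydroboration/B-alkyl Suzuki coupling attaches the bought arene (ring A), then a Pd-catalysed C–O coupling closes the dihydropyran (ring B), the only ring formed.

Assumption: (R)-(−)-linalool of ≥98% ee and D-threonine are the purchased chiral materials; side-chain carbons are called C1'–C12' counted outward from chroman C2 (ketone = C9', carbinol = C10').
Note: TIPS = tri(propan-2-yl)silyl, TBS = tert-butyl(dimethyl)silyl; in 8–11 the chroman C2 descriptor reads S, and in 24 the oxirane C2 descriptor reads R, by a change of CIP priority only – the centres themselves are unchanged.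

## Route

Step 1
Reactants: 1 3-bromo-5-methylphenol
Product: 2 3-bromo-4-chloro-5-methylphenol
Conditions: SO2Cl2 (1.05 equiv), CH2Cl2, 0 °C to rt
Reagents that add atoms: sulfuryl chloride O=S(=O)(Cl)Cl
Why: Electrophilic aromatic chlorination goes para to the phenol OH (as in the chlorination of 3,5-xylenol), placing Cl between Br and CH3, and minor ortho isomers are removed by crystallisation.

Step 2
Reactants: 2 3-bromo-4-chloro-5-methylphenol
Product: 3 (3-bromo-4-chloro-5-methylphenoxy)tri(propan-2-yl)silane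
Conditions: TIPSCl (1.2 equiv), imidazole (2.5 equiv), DMF, rt
Reagents that add atoms: chlorotri(propan-2-yl)silane CC(C)[Si](Cl)(C(C)C)C(C)C
Why: O-Silylation gives a bulky aryl silyl ether that should survive base, hydride, organomagnesium and oxidant and falls to fluoride at the end.

Step 3
Reactants: 4 (R)-(−)-linalool [(3R)-3,7-dimethylocta-1,6-dien-3-ol]; 3 (3-bromo-4-chloro-5-methylphenoxy)tri(propan-2-yl)silane
Product: 6 (3R)-1-[2-chloro-3-methyl-5-(TIPSO)phenyl]-3,7-dimethyloct-6-en-3-ol, via B-alkyl-9-BBN borane 5 (not isolated)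
Conditions: 9-BBN (1.3 equiv), THF, 0 °C to rt; then 3, PdCl2(dppf) (3 mol%), aq K3PO4 (3 equiv), DMF, 50 °C
Reagents that add atoms: none
Why: Anti-Markovnikov hydroboration of the vinyl group (9-BBN leaves the trisubstituted alkene alone) is followed by B-alkyl Suzuki–Miyaura coupling at C–Br in preference to C–Cl, and the linalool carbinol centre is not touched.

Step 4
Reactants: 6 (3R)-1-[2-chloro-3-methyl-5-(TIPSO)phenyl]-3,7-dimethyloct-6-en-3-ol
Product: 7 {[(2R)-2,8-dimethyl-2-(4-methylpent-3-en-1-yl)-3,4-dihydro-2H-chromen-6-yl]oxy}tri(propan-2-yl)silane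
Conditions: Pd(OAc)2 (5 mol%), tBuXPhos (7.5 mol%), Cs2CO3 (1.5 equiv), toluene, 90 °C
Reagents that add atoms: none
Why: Intramolecular Buchwald–Hartwig C–O coupling closes ring B after zerovalent palladium inserts into the aryl chloride; the tertiary alkoxide has no hydrogen on the carbinol carbon, so no reductive side path exists, and the O–C2 bond is never broken, so the linalool centre is retained as (2R).

Step 5
Reactants: 7 {[(2R)-2,8-dimethyl-2-(4-methylpent-3-en-1-yl)-3,4-dihydro-2H-chromen-6-yl]oxy}tri(propan-2-yl)silane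
Product: 8 ({(2S)-2-[2-(3,3-dimethyloxiran-2-yl)ethyl]-2,8-dimethyl-3,4-dihydro-2H-chromen-6-yl}oxy)tri(propan-2-yl)silane
Conditions: mCPBA (1.1 equiv), CH2Cl2, 0 °C
Reagents that add atoms: 3-chloroperoxybenzoic acid OOC(=O)c1cccc(Cl)c1
Why: Prilezhaev epoxidation of the only alkene gives a 1:1 mixture at the new oxirane carbon, which is erased in step 7.

Step 6
Reactants: 8 ({(2S)-2-[2-(3,3-dimethyloxiran-2-yl)ethyl]-2,8-dimethyl-3,4-dihydro-2H-chromen-6-yl}oxy)tri(propan-2-yl)silane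
Product: 9 5-[(2S)-2,8-dimethyl-6-(TIPSO)-3,4-dihydro-2H-chromen-2-yl]-2-methylpent-1-en-3-ol
Conditions: Al(Oi-Pr)3 (2 equiv), toluene, 110 °C
Reagents that add atoms: none
Why: Aluminium-alkoxide-mediated epoxide-to-allylic-alcohol isomerisation opens the oxirane at its tertiary carbon with loss of a methyl proton, giving the isopropenyl carbinol needed for the Claisen step; the carbinol centre (both epimers) is sacrificial.

Step 7
Reactants: 9 5-[(2S)-2,8-dimethyl-6-(TIPSO)-3,4-dihydro-2H-chromen-2-yl]-2-methylpent-1-en-3-ol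
Product: 12 ethyl (4E)-7-[(2R)-2,8-dimethyl-6-(TIPSO)-3,4-dihydro-2H-chromen-2-yl]-4-methylhept-4-enoate, via mixed orthoester 10 (not isolated), via ketene acetal 11 (not isolated)
Conditions: MeC(OEt)3 (6 equiv), EtCO2H (10 mol%), 140 °C, EtOH distilled off
Reagents that add atoms: triethyl orthoacetate CC(OCC)(OCC)OCC
Why: Johnson–Claisen [3,3]-sigmatropic rearrangement through a chair transition state with the C2' chain pseudo-equatorial forms the C5'–C6' bond and the (E)-C3'=C4' olefin (E ≥ 95:5 expected) while destroying the mixed carbinol centre.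

Step 8
Reactants: 12 ethyl (4E)-7-[(2R)-2,8-dimethyl-6-(TIPSO)-3,4-dihydro-2H-chromen-2-yl]-4-methylhept-4-enoate
Product: 13 (4E)-7-[(2R)-2,8-dimethyl-6-(TIPSO)-3,4-dihydro-2H-chromen-2-yl]-4-methylhept-4-en-1-ol
Conditions: i-Bu2AlH (2.5 equiv), CH2Cl2, −78 to 0 °C; aq potassium sodium tartrate work-up
Reagents that add atoms: none
Why: Hydride reduction of the ester to the primary alcohol leaves the aryl silyl ether, the chroman and the alkene untouched.

Step 9
Reactants: 13 (4E)-7-[(2R)-2,8-dimethyl-6-(TIPSO)-3,4-dihydro-2H-chromen-2-yl]-4-methylhept-4-en-1-ol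
Product: 14 {[(2R)-2-[(3E)-7-bromo-4-methylhept-3-en-1-yl]-2,8-dimethyl-3,4-dihydro-2H-chromen-6-yl]oxy}tri(propan-2-yl)silane
Conditions: CBr4 (1.3 equiv), PPh3 (1.4 equiv), CH2Cl2, 0 °C
Reagents that add atoms: carbon tetrabromide BrC(Br)(Br)Br
Why: Appel bromination turns the primary alcohol into the C7' bromide under neutral conditions.

Step 10
Reactants: 15 D-threonine [(2R,3S)-2-amino-3-hydroxybutanoic acid]
Product: 18 (2R,3S)-2-bromo-3-hydroxybutanoic acid, via diazonium carboxylate 16 (not isolated), via α-lactone 17 (not isolated)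
Conditions: NaNO2 (1.5 equiv), KBr (3.5 equiv), 1.25 M aq H2SO4, −5 to 0 °C
Reagents that add atoms: potassium bromide [K+].[Br-]
Why: Diazotisation with bromide capture proceeds through the α-lactone (double inversion), so C2 is substituted with net retention and C3 is untouched.

Step 11
Reactants: 18 (2R,3S)-2-bromo-3-hydroxybutanoic acid
Product: 19 potassium (2S,3S)-3-methyloxirane-2-carboxylate
Conditions: KOH (2.0 equiv), EtOH, −20 °C to rt
Reagents that add atoms: potassium hydroxide [K+].[OH-]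
Why: Intramolecular Williamson (SN2) closure by the C3 alkoxide inverts C2 and gives the cis-epoxide, whose methyl-bearing carbon (future C8') keeps the threonine configuration.

Step 12
Reactants: 19 potassium (2S,3S)-3-methyloxirane-2-carboxylate
Product: 21 (2S,3S)-N-methoxy-N,3-dimethyloxirane-2-carboxamide, via mixed pivalic anhydride 20 (not isolated)
Conditions: t-BuCOCl (1.05 equiv), THF, 0 °C; then MeNHOMe·HCl (1.2 equiv), N-methylmorpholine (2.2 equiv), 0 °C to rt
Reagents that add atoms: N,O-dimethylhydroxylamine hydrochloride CNOC.Cl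
Why: Mixed-anhydride amidation, in which the amine attacks the unhindered epoxy-acyl carbonyl, gives the Weinreb amide without touching either stereocentre.

Step 13
Reactants: 21 (2S,3S)-N-methoxy-N,3-dimethyloxirane-2-carboxamide
Product: 23 3-methyl-1-[(2S,3S)-3-methyloxiran-2-yl]but-2-en-1-one, via chelated tetrahedral adduct 22 (not isolated)
Conditions: Me2C=CHMgBr (1.3 equiv), THF, −20 to 0 °C; then pH 7 buffer
Reagents that add atoms: 2-methylprop-1-en-1-ylmagnesium bromide CC(C)=C[Mg]Br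
Why: Weinreb ketone synthesis: the stable magnesium chelate stops at mono-addition and releases the enone (C9'–C12' skeleton) only on work-up.

Step 14
Reactants: 23 3-methyl-1-[(2S,3S)-3-methyloxiran-2-yl]but-2-en-1-one
Product: 24 (1R)-3-methyl-1-[(2R,3S)-3-methyloxiran-2-yl]but-2-en-1-ol
Conditions: NaBH4 (1.0 equiv), CeCl3·7H2O (1.1 equiv), MeOH, −78 °C
Reagents that add atoms: none
Why: Luche 1,2-reduction of the epoxy enone: with the metal held between carbonyl and oxirane oxygens, hydride arrives on the face away from the oxirane CH(CH3) carbon and gives the anti epoxy alcohol, so the threonine-derived C9' sets C10' as R.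

Step 15
Reactants: 24 (1R)-3-methyl-1-[(2R,3S)-3-methyloxiran-2-yl]but-2-en-1-ol
Product: 25 tert-butyl(dimethyl){[(1R)-3-methyl-1-[(2S,3S)-3-methyloxiran-2-yl]but-2-en-1-yl]oxy}silane
Conditions: TBSCl (1.3 equiv), imidazole (2.5 equiv), DMF, rt
Reagents that add atoms: tert-butyl(chloro)dimethylsilane CC(C)(C)[Si](C)(C)Cl
Why: Silylation masks C10'–OH so that only C9'–OH is oxidised later, and its bulk steers the nucleophile to the distal epoxide carbon.

Step 16
Reactants: 14 {[(2R)-2-[(3E)-7-bromo-4-methylhept-3-en-1-yl]-2,8-dimethyl-3,4-dihydro-2H-chromen-6-yl]oxy}tri(propan-2-yl)silane; 25 tert-butyl(dimethyl){[(1R)-3-methyl-1-[(2S,3S)-3-methyloxiran-2-yl]but-2-en-1-yl]oxy}silane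
Product: 27 (3E,8S,9S,10R)-10-(TBSO)-1-[(2R)-2,8-dimethyl-6-(TIPSO)-3,4-dihydro-2H-chromen-2-yl]-4,8,12-trimethyltrideca-3,11-dien-9-ol, via Grignard reagent 26 (not isolated)
Conditions: 14, Mg, THF, 40 °C; then 25 (1.5 equiv), CuI (10 mol%), THF, −40 to 0 °C; pH 7 buffer
Reagents that add atoms: none
Why: Copper-catalysed SN2 opening of the cis-epoxide by the alkyl Grignard at the less hindered, methyl-bearing carbon remote from the silyloxy group forms C7'–C8' with inversion, which sets 8'S, while C9' and C10' are untouched.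

Step 17
Reactants: 27 (3E,8S,9S,10R)-10-(TBSO)-1-[(2R)-2,8-dimethyl-6-(TIPSO)-3,4-dihydro-2H-chromen-2-yl]-4,8,12-trimethyltrideca-3,11-dien-9-ol
Product: 28 (3E,8S,10R)-10-(TBSO)-1-[(2R)-2,8-dimethyl-6-(TIPSO)-3,4-dihydro-2H-chromen-2-yl]-4,8,12-trimethyltrideca-3,11-dien-9-one
Conditions: Dess–Martin periodinane (1.5 equiv), CH2Cl2, 0 °C to rt
Reagents that add atoms: none
Why: Dess–Martin oxidation under near-neutral conditions turns the sacrificial C9' carbinol into the ketone without epimerising the flanking C8' and C10' centres.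

Step 18
Reactants: 28 (3E,8S,10R)-10-(TBSO)-1-[(2R)-2,8-dimethyl-6-(TIPSO)-3,4-dihydro-2H-chromen-2-yl]-4,8,12-trimethyltrideca-3,11-dien-9-one
Product: 29 (3E,8S,10R)-10-hydroxy-1-[(2R)-6-hydroxy-2,8-dimethyl-3,4-dihydro-2H-chromen-2-yl]-4,8,12-trimethyltrideca-3,11-dien-9-one (CNP0273237.1)
Conditions: TBAF (3 equiv), AcOH (3 equiv), THF, 0 °C to rt, argon
Reagents that add atoms: none
Why: Fluoride cleaves the aryl TIPS and the secondary TBS ether in one operation, and acetic acid buffering suppresses enolisation of the α-hydroxy ketone and oxidation of the chromanol.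

## Compound list

1 | 3-bromo-5-methylphenol | Cc1cc(O)cc(Br)c1 | starting material
2 | 3-bromo-4-chloro-5-methylphenol | Cc1cc(O)cc(Br)c1Cl | intermediate
3 | (3-bromo-4-chloro-5-methylphenoxy)tri(propan-2-yl)silane | Cc1cc(O[Si](C(C)C)(C(C)C)C(C)C)cc(Br)c1Cl | intermediate
4 | (R)-(−)-linalool, (3R)-3,7-dimethylocta-1,6-dien-3-ol | CC(C)=CCC[C@@](C)(O)C=C | starting material
5 | (3S)-1-(9-borabicyclo[3.3.1]nonan-9-yl)-3,7-dimethyloct-6-en-3-ol | CC(C)=CCC[C@@](C)(O)CCB1C2CCCC1CCC2 | intermediate (not isolated)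
6 | (3R)-1-[2-chloro-3-methyl-5-(TIPSO)phenyl]-3,7-dimethyloct-6-en-3-ol | CC(C)=CCC[C@@](C)(O)CCc1cc(O[Si](C(C)C)(C(C)C)C(C)C)cc(C)c1Cl | intermediate
7 | {[(2R)-2,8-dimethyl-2-(4-methylpent-3-en-1-yl)-3,4-dihydro-2H-chromen-6-yl]oxy}tri(propan-2-yl)silane | CC(C)=CCC[C@]1(C)CCc2cc(O[Si](C(C)C)(C(C)C)C(C)C)cc(C)c2O1 | intermediate
8 | ({(2S)-2-[2-(3,3-dimethyloxiran-2-yl)ethyl]-2,8-dimethyl-3,4-dihydro-2H-chromen-6-yl}oxy)tri(propan-2-yl)silane, both oxirane epimers | CC1(C)OC1CC[C@]1(C)CCc2cc(O[Si](C(C)C)(C(C)C)C(C)C)cc(C)c2O1 | intermediate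
9 | 5-[(2S)-2,8-dimethyl-6-(TIPSO)-3,4-dihydro-2H-chromen-2-yl]-2-methylpent-1-en-3-ol, both carbinol epimers | C=C(C)C(O)CC[C@]1(C)CCc2cc(O[Si](C(C)C)(C(C)C)C(C)C)cc(C)c2O1 | intermediate
10 | ({(2S)-2-[3-(1,1-diethoxyethoxy)-4-methylpent-4-en-1-yl]-2,8-dimethyl-3,4-dihydro-2H-chromen-6-yl}oxy)tri(propan-2-yl)silane (mixed orthoester) | C=C(C)C(OC(C)(OCC)OCC)CC[C@]1(C)CCc2cc(O[Si](C(C)C)(C(C)C)C(C)C)cc(C)c2O1 | intermediate (not isolated)
11 | ({(2S)-2-[3-(1-ethoxyethenyloxy)-4-methylpent-4-en-1-yl]-2,8-dimethyl-3,4-dihydro-2H-chromen-6-yl}oxy)tri(propan-2-yl)silane (ketene acetal) | C=C(C)C(OC(=C)OCC)CC[C@]1(C)CCc2cc(O[Si](C(C)C)(C(C)C)C(C)C)cc(C)c2O1 | intermediate (not isolated)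
12 | ethyl (4E)-7-[(2R)-2,8-dimethyl-6-(TIPSO)-3,4-dihydro-2H-chromen-2-yl]-4-methylhept-4-enoate | CCOC(=O)CC/C(C)=C/CC[C@]1(C)CCc2cc(O[Si](C(C)C)(C(C)C)C(C)C)cc(C)c2O1 | intermediate
13 | (4E)-7-[(2R)-2,8-dimethyl-6-(TIPSO)-3,4-dihydro-2H-chromen-2-yl]-4-methylhept-4-en-1-ol | OCCC/C(C)=C/CC[C@]1(C)CCc2cc(O[Si](C(C)C)(C(C)C)C(C)C)cc(C)c2O1 | intermediate
14 | {[(2R)-2-[(3E)-7-bromo-4-methylhept-3-en-1-yl]-2,8-dimethyl-3,4-dihydro-2H-chromen-6-yl]oxy}tri(propan-2-yl)silane | BrCCC/C(C)=C/CC[C@]1(C)CCc2cc(O[Si](C(C)C)(C(C)C)C(C)C)cc(C)c2O1 | intermediate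
15 | D-threonine, (2R,3S)-2-amino-3-hydroxybutanoic acid | C[C@H](O)[C@@H](N)C(=O)O | starting material
16 | (1R,2S)-1-carboxylato-2-hydroxypropane-1-diazonium | C[C@H](O)[C@@H]([N+]#N)C(=O)[O-] | intermediate (not isolated)
17 | (3S)-3-[(1S)-1-hydroxyethyl]oxiran-2-one (α-lactone) | C[C@H](O)[C@@H]1OC1=O | intermediate (not isolated)
18 | (2R,3S)-2-bromo-3-hydroxybutanoic acid | C[C@H](O)[C@@H](Br)C(=O)O | intermediate
19 | potassium (2S,3S)-3-methyloxirane-2-carboxylate (cis) | C[C@@H]1O[C@@H]1C(=O)[O-].[K+] | intermediate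
20 | (2S,3S)-3-methyloxirane-2-carboxylic 2,2-dimethylpropanoic anhydride | C[C@@H]1O[C@@H]1C(=O)OC(=O)C(C)(C)C | intermediate (not isolated)
21 | (2S,3S)-N-methoxy-N,3-dimethyloxirane-2-carboxamide | C[C@@H]1O[C@@H]1C(=O)N(C)OC | intermediate
22 | bromomagnesium 1-[methoxy(methyl)amino]-3-methyl-1-[(2S,3S)-3-methyloxiran-2-yl]but-2-en-1-olate (tetrahedral adduct) | C[C@@H]1O[C@@H]1C(O[Mg]Br)(N(C)OC)C=C(C)C | intermediate (not isolated)
23 | 3-methyl-1-[(2S,3S)-3-methyloxiran-2-yl]but-2-en-1-one | C[C@@H]1O[C@@H]1C(=O)C=C(C)C | intermediate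
24 | (1R)-3-methyl-1-[(2R,3S)-3-methyloxiran-2-yl]but-2-en-1-ol | C[C@@H]1O[C@@H]1[C@H](O)C=C(C)C | intermediate
25 | tert-butyl(dimethyl){[(1R)-3-methyl-1-[(2S,3S)-3-methyloxiran-2-yl]but-2-en-1-yl]oxy}silane | C[C@@H]1O[C@@H]1[C@H](O[Si](C)(C)C(C)(C)C)C=C(C)C | intermediate
26 | bromo{(4E)-7-[(2R)-2,8-dimethyl-6-(TIPSO)-3,4-dihydro-2H-chromen-2-yl]-4-methylhept-4-en-1-yl}magnesium | Br[Mg]CCC/C(C)=C/CC[C@]1(C)CCc2cc(O[Si](C(C)C)(C(C)C)C(C)C)cc(C)c2O1 | intermediate (not isolated)
27 | (3E,8S,9S,10R)-10-(TBSO)-1-[(2R)-2,8-dimethyl-6-(TIPSO)-3,4-dihydro-2H-chromen-2-yl]-4,8,12-trimethyltrideca-3,11-dien-9-ol | CC(C)=C[C@@H](O[Si](C)(C)C(C)(C)C)[C@@H](O)[C@@H](C)CCC/C(C)=C/CC[C@]1(C)CCc2cc(O[Si](C(C)C)(C(C)C)C(C)C)cc(C)c2O1 | intermediate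
28 | (3E,8S,10R)-10-(TBSO)-1-[(2R)-2,8-dimethyl-6-(TIPSO)-3,4-dihydro-2H-chromen-2-yl]-4,8,12-trimethyltrideca-3,11-dien-9-one | CC(C)=C[C@@H](O[Si](C)(C)C(C)(C)C)C(=O)[C@@H](C)CCC/C(C)=C/CC[C@]1(C)CCc2cc(O[Si](C(C)C)(C(C)C)C(C)C)cc(C)c2O1 | intermediate
29 | (3E,8S,10R)-10-hydroxy-1-[(2R)-6-hydroxy-2,8-dimethyl-3,4-dihydro-2H-chromen-2-yl]-4,8,12-trimethyltrideca-3,11-dien-9-one | CC(C)=C[C@@H](O)C(=O)[C@@H](C)CCC/C(C)=C/CC[C@]1(C)CCc2cc(O)cc(C)c2O1 | target

## Step count and risks

Total: 18 steps. Longest linear sequence: 12 steps (1 to 29 through steps 1–9 and 16–18). The epoxide branch 15 to 25 is 6 steps (steps 10–15).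

The three steps most likely to fail:

**Step 16 (copper-catalysed Grignard opening of the internal epoxide).** The risks are a sluggish reaction of the valuable Grignard reagent, halohydrin formation from magnesium bromide, or attack at the wrong carbon. The fallback replaces the organocopper by a sulfonyl-stabilised carbanion and sets out from 14. Displacement with PhSO2Na (DMF, 60 °C) gives {[(2R)-2-[(3E)-7-(benzenesulfonyl)-4-methylhept-3-en-1-yl]-2,8-dimethyl-3,4-dihydro-2H-chromen-6-yl]oxy}tri(propan-2-yl)silane F5. Its lithio derivative (n-BuLi, THF, −78 °C) opens epoxide 25 in the presence of BF3·OEt2 at the same methyl-bearing carbon with inversion, giving (3E,7RS,8R,9S,10R)-7-(benzenesulfonyl)-10-(TBSO)-1-[(2R)-2,8-dimethyl-6-(TIPSO)-3,4-dihydro-2H-chromen-2-yl]-4,8,12-trimethyltrideca-3,11-dien-9-ol F6 (C8 geometry as in 27; the descriptor changes by priority). Reductive desulfonylation with sodium amalgam Na(Hg) and Na2HPO4 in MeOH at −20 °C removes the sulfone; the hydroxyl is γ to sulfur, so no Julia elimination can occur. The fallback comes back to the route at 27.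

**Step 4 (Pd C–O coupling at an electron-rich, doubly ortho-substituted aryl chloride).** The risk is that oxidative addition stalls. The fallback moves the ring closure onto an aryl bromide by changing the arene and sets out from 1. Para-bromination (NBS, MeCN, 0 °C) gives 3,4-dibromo-5-methylphenol F1, and silylation (TIPSCl, imidazole) gives (3,4-dibromo-5-methylphenoxy)tri(propan-2-yl)silane F2. Coupling with borane 5 under the step 3 conditions is then site-selective rather than halogen-selective: the C3–Br is less hindered and meta to the oxygen donor. It gives (3R)-1-[2-bromo-3-methyl-5-(TIPSO)phenyl]-3,7-dimethyloct-6-en-3-ol F3, whose aryl bromide closes under the same Pd(OAc)2/tBuXPhos/Cs2CO3 system at 60–70 °C. The fallback comes back at 7.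

**Step 14 (anti-selective reduction that sets C10').** The risk is an insufficient diastereomer ratio. The fallback sets the carbinol in a C–C bond-forming addition instead of a hydride delivery and sets out from 21. Reduction with i-Bu2AlH (THF, −78 °C) gives (2S,3S)-3-methyloxirane-2-carbaldehyde F4, used crude because it is volatile. Addition of 2-methylprop-1-en-1-ylmagnesium bromide in THF at −78 °C under Felkin–Anh control (oxirane C–O anti to the incoming nucleophile) gives the same anti epoxy alcohol. The fallback comes back at 24.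

## Further compounds

F1 | step 4 | 3,4-dibromo-5-methylphenol | Cc1cc(O)cc(Br)c1Br
F2 | step 4 | (3,4-dibromo-5-methylphenoxy)tri(propan-2-yl)silane | Cc1cc(O[Si](C(C)C)(C(C)C)C(C)C)cc(Br)c1Br
F3 | step 4 | (3R)-1-[2-bromo-3-methyl-5-(TIPSO)phenyl]-3,7-dimethyloct-6-en-3-ol | CC(C)=CCC[C@@](C)(O)CCc1cc(O[Si](C(C)C)(C(C)C)C(C)C)cc(C)c1Br
F4 | step 14 | (2S,3S)-3-methyloxirane-2-carbaldehyde | C[C@@H]1O[C@@H]1C=O
F5 | step 16 | {[(2R)-2-[(3E)-7-(benzenesulfonyl)-4-methylhept-3-en-1-yl]-2,8-dimethyl-3,4-dihydro-2H-chromen-6-yl]oxy}tri(propan-2-yl)silane | O=S(=O)(CCC/C(C)=C/CC[C@]1(C)CCc2cc(O[Si](C(C)C)(C(C)C)C(C)C)cc(C)c2O1)c1ccccc1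
F6 | step 16 | (3E,7RS,8R,9S,10R)-7-(benzenesulfonyl)-10-(TBSO)-1-[(2R)-2,8-dimethyl-6-(TIPSO)-3,4-dihydro-2H-chromen-2-yl]-4,8,12-trimethyltrideca-3,11-dien-9-ol | CC(C)=C[C@@H](O[Si](C)(C)C(C)(C)C)[C@@H](O)[C@@H](C)C(CC/C(C)=C/CC[C@]1(C)CCc2cc(O[Si](C(C)C)(C(C)C)C(C)C)cc(C)c2O1)S(=O)(=O)c1ccccc1
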